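**Retrosynthetic overview**
- 19 comes from 18 by reduction of three acyl groups with i-Bu2AlH. 18 comes from 16 and 17 by Heck coupling at C5–Br. 16 is the C3 epimer of ester 15, which is made from acid 14.
- Feature (benzofuran numbering: O1, aryl-bearing C2, C3 carrying the CH2OH carbon C9, ring A fused at C3a/C7a): with C9 at the acid level, the unit O–C2–C3–C9 is a β-hydroxy acid. C2, C3, C9 and one oxygen can therefore be held as an oxetan-2-one, whose O-benzylic carbon C2 can alkylate the ring A oxygen on C7a.
- 14 comes from 12 by a ring switch. The C7a phenoxide displaces the lactone carboxylate at C2 with inversion (O1–C2 bond), driven by release of the four-ring strain.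
- 12 comes from 8 and 10 by an alkaloid-catalysed ketene–aldehyde [2+2] cycloaddition, which forms C2–C3 and C9–O and sets both stereocentres (oxetanone C4 = later C2, oxetanone C2 = later C9). 8 derives from 5-bromo-o-vanillin 1 and 10 from syringaldehyde 9.
- Ring order: rings A and B are bought, the oxetanone closes in step 7, and the dihydrofuran ring closes in step 8 as the oxetanone opens.

Key step: step 7

Assumption: the facial sense of O-trimethylsilylquinidine is carried over from the alkylketene series and is unproven for this ketene/aldehyde pair; if a correlation on 16 shows the antipode, the pseudoenantiomeric O-trimethylsilylquinine is used and nothing else changes.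

**Step 1**
Reactants: 1 5-bromo-2-hydroxy-3-methoxybenzaldehyde
Product: 2 5-bromo-2-(tert-butyldimethylsilyloxy)-3-methoxybenzaldehyde
Conditions: TBSCl, imidazole, DMF, rt
Reagents that add atoms: tert-butyldimethylsilyl chloride, CC(C)(C)[Si](C)(C)Cl
Why: Imidazole-promoted silylation of a phenol is routine, and this silyl group is chosen because fluoride later converts it directly into the phenoxide needed in step 8.

**Step 2**
Reactants: 2 5-bromo-2-(tert-butyldimethylsilyloxy)-3-methoxybenzaldehyde
Product: 3 5-bromo-2-(tert-butyldimethylsilyloxy)-3-methoxystyrene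
Conditions: MePPh3Br (1.3 equiv), KOt-Bu (1.2 equiv), THF, 0 °C to rt
Reagents that add atoms: methyltriphenylphosphonium bromide, C[P+](c1ccccc1)(c1ccccc1)c1ccccc1.[Br-]
Why: This is a Wittig methylenation of an aromatic aldehyde, in which base is kept below the amount of phosphonium salt so that no free alkoxide attacks the aryl silyl ether, and the aryl bromide is inert.

**Step 3**
Reactants: 3 5-bromo-2-(tert-butyldimethylsilyloxy)-3-methoxystyrene
Product: 5 2-[5-bromo-2-(tert-butyldimethylsilyloxy)-3-methoxyphenyl]ethanol, via B-alkyl-9-BBN adduct 4 (not isolated)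
Conditions: 9-BBN, THF, 0 °C to rt; then NaBO3·4H2O, THF/H2O, rt
Reagents that add atoms: sodium perborate tetrahydrate, [Na+].[O-]OB=O.O.O.O.O
Why: In this hydroboration–oxidation, 9-BBN places boron on the terminal carbon of styrenes for steric reasons, and perborate oxidises the C–B bond at a pH that the doubly ortho-flanked aryl silyl ether should tolerate.

**Step 4**
Reactants: 5 2-[5-bromo-2-(tert-butyldimethylsilyloxy)-3-methoxyphenyl]ethanol
Product: 7 2-[5-bromo-2-(tert-butyldimethylsilyloxy)-3-methoxyphenyl]acetic acid, via arylacetaldehyde 6 (not isolated)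
Conditions: TEMPO (cat.), NaClO2 (2 equiv), NaOCl (cat.), MeCN, sodium phosphate buffer pH 6.7, 35 °C
Reagents that add atoms: sodium chlorite, [Na+].[O-]Cl=O
Why: TEMPO-catalysed oxidation with NaClO2 as terminal oxidant takes electron-rich 2-arylethanols through the aldehyde to arylacetic acids near neutral pH, where the silyl ether stays on and the catalytic amount of hypochlorite limits ring chlorination.

**Step 5**
Reactants: 7 2-[5-bromo-2-(tert-butyldimethylsilyloxy)-3-methoxyphenyl]acetic acid
Product: 8 2-[5-bromo-2-(tert-butyldimethylsilyloxy)-3-methoxyphenyl]acetyl chloride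
Conditions: (COCl)2 (1.3 equiv), DMF (cat.), CH2Cl2, 0 °C to rt; volatiles removed in vacuo, used at once
Reagents that add atoms: oxalyl chloride, O=C(Cl)C(Cl)=O
Why: Acid chloride formation through the chloroiminium salt from (COCl)2 and DMF gives only gaseous by-products, so 8 can be freed from HCl and used crude before the silyl ether oxygen can attack the acyl chloride.

**Step 6**
Reactants: 9 syringaldehyde (4-hydroxy-3,5-dimethoxybenzaldehyde)
Product: 10 4-formyl-2,6-dimethoxyphenyl pivalate
Conditions: t-BuCOCl, Et3N, DMAP (cat.), CH2Cl2, 0 °C to rt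
Reagents that add atoms: pivaloyl chloride, CC(C)(C)C(=O)Cl
Why: DMAP-catalysed O-acylation of a phenol turns the donor hydroxyl group into an acceptor that survives amines and fluoride and is removed by the last hydride reduction.

**Step 7**
Reactants: 8 2-[5-bromo-2-(tert-butyldimethylsilyloxy)-3-methoxyphenyl]acetyl chloride; 10 4-formyl-2,6-dimethoxyphenyl pivalate
Product: 12 (3S,4S)-cis-3-[5-bromo-2-(tert-butyldimethylsilyloxy)-3-methoxyphenyl]-4-[3,5-dimethoxy-4-(pivaloyloxy)phenyl]oxetan-2-one, via arylketene 11 (not isolated)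
Conditions: O-trimethylsilylquinidine (15 mol %), LiClO4 (2 equiv), i-Pr2NEt (2.5 equiv), 10 (1.5 equiv), CH2Cl2/Et2O, −78 °C, 8 added over 4 h; cold aqueous work-up; cis isomer freed from any trans isomer on cold silica
Reagents that add atoms: none
Why: Proposed new method: i-Pr2NEt dehydrochlorinates 8 to arylketene 11, the quinuclidine nitrogen adds to its central carbon to give a Z-configured acylammonium enolate, this adds through C3 to the lithium-bound carbonyl carbon of 10 (C2–C3 bond), and the lithium aldolate then attacks the acylammonium carbon (C9–O bond) and releases the catalyst. The closest known reaction type is the cinchona alkaloid/lithium salt catalysed acyl halide–aldehyde cyclocondensation to cis-3,4-disubstituted β-lactones, established for alkyl-substituted ketenes, and alkaloid-bound enolates of arylketenes are known nucleophiles toward imines and halogenating agents, so their union with an aromatic aldehyde is the untested part. The oxetan-2-one ring closes by 4-exo-trig attack of the alkoxide on the activated acyl carbon. C3 is set by the alkaloid, which shields one face of the bound enolate, and C4 (the later C2) is set relative to C3 by the closed lithium-bridged chair with ring B of the aldehyde equatorial, which translates the Z-enolate into the cis-lactone. The step needs enantio- and cis-selectivity together, because only C4 is carried into the target, and it needs the enolate to choose the aldehyde over a second ketene, which slow addition of 8, excess 10 and the bulky ortho-silyloxy group next to the ketene-bearing carbon should secure. The pivalate raises the electrophilicity of 10 and, together with the two methoxy groups meta to C4, holds back ionisation of the lactone C4–O bond and loss of CO2.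

**Step 8**
Reactants: 12 (3S,4S)-cis-β-lactone
Product: 14 (2R,3S)-cis-5-bromo-2-[3,5-dimethoxy-4-(pivaloyloxy)phenyl]-7-methoxy-2,3-dihydrobenzofuran-3-carboxylic acid, via tetrabutylammonium phenoxide 13 (not isolated)
Conditions: Bu4NF (1.05 equiv, THF solution dried over 4 Å sieves), THF, −78 to −20 °C; then cold 0.5 M HCl
Reagents that add atoms: none
Why: Proposed new method: fluoride removes the silyl group and leaves the naked phenoxide 13, whose oxygen can reach the rear of the strained O-benzylic C4–O bond through an envelope-shaped five-membered transition state (5-exo-tet, SN2) and expel the carboxylate, so the O1–C2 bond forms with inversion at C4 (S to R), C3 is untouched, and the cis-lactone maps onto the cis-2,3-disubstituted dihydrobenzofuran; addition of the phenoxide to the acyl carbon should be reversible under aprotic conditions, since aldolates of aryl esters are known to close to β-lactones with loss of phenoxide, whereas the alkylation releases the ring strain, ends in a carboxylate and cannot revert; the electron-poor ring B keeps the substitution on the SN2 side, the low temperature holds back loss of CO2 to the stilbene, and any epimerisation at C3 is harmless because C3 is equilibrated in step 10; the closest known reaction types are alkyl–oxygen opening of β-lactones by phenoxides, carboxylates, azide and thiolates with inversion, and conversion of β-lactones carrying a tethered oxygen nucleophile into tetrahydrofurans with inversion.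

**Step 9**
Reactants: 14 (2R,3S)-cis-acid
Product: 15 methyl (2R,3S)-cis-5-bromo-2-[3,5-dimethoxy-4-(pivaloyloxy)phenyl]-7-methoxy-2,3-dihydrobenzofuran-3-carboxylate
Conditions: MeI, KHCO3, DMF, rt
Reagents that add atoms: iodomethane, CI
Why: SN2 O-alkylation of the potassium carboxylate by MeI uses a base too weak to touch the pivalate, and any C3 epimerisation would only anticipate step 10.

**Step 10**
Reactants: 15 methyl (2R,3S)-cis-ester
Product: 16 methyl (2R,3R)-trans-5-bromo-2-[3,5-dimethoxy-4-(pivaloyloxy)phenyl]-7-methoxy-2,3-dihydrobenzofuran-3-carboxylate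
Conditions: DBU (1 equiv), toluene, 50 °C
Reagents that add atoms: none
Why: In this base-mediated epimerisation α to an ester, reversible deprotonation of the benzylic, ester-activated C3–H drains the cis isomer into the more stable trans isomer under the control of C2, C2 should stay intact because expulsion of the ring A phenoxide from the enolate would be the reverse of a 5-endo-trig closure, and a non-nucleophilic amidine is used because an alkoxide would strip the aryl pivalate and open a quinone methide path that erases C2.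

**Step 11**
Reactants: 16 methyl (2R,3R)-trans-ester; 17 methyl acrylate
Product: 18 methyl (2R,3R)-trans-2-[3,5-dimethoxy-4-(pivaloyloxy)phenyl]-7-methoxy-5-[(E)-3-methoxy-3-oxoprop-1-enyl]-2,3-dihydrobenzofuran-3-carboxylate
Conditions: Pd(OAc)2 (5 mol %), P(o-tol)3 (12 mol %), Et3N, DMF, 90 °C
Reagents that add atoms: none
Why: In this Mizoroki–Heck reaction, zerovalent palladium inserts into the unhindered C5–Br bond, syn insertion of the acrylate and syn β-hydride elimination give the E-cinnamate, and the amine cannot harm C3 because the trans isomer is already the thermodynamic one.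

**Step 12**
Reactants: 18 trans-diester pivalate
Product: 19 (2R,3S)-2-(4-hydroxy-3,5-dimethoxyphenyl)-3-(hydroxymethyl)-5-[(E)-3-hydroxyprop-1-enyl]-7-methoxy-2,3-dihydrobenzofuran (target)
Conditions: i-Bu2AlH (10 equiv), CH2Cl2, −78 to 0 °C; aq. potassium sodium tartrate
Reagents that add atoms: none
Why: i-Bu2AlH reduces the C3 ester and, in 1,2-fashion, the cinnamate to primary alcohols and cleaves the pivalate reductively to the phenol in one operation, no stereocentre is touched, and the C3 descriptor changes from R to S only because CH2OH ranks below C2.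

**Compound list**
1 | 5-bromo-2-hydroxy-3-methoxybenzaldehyde (5-bromo-o-vanillin) | COc1cc(Br)cc(C=O)c1O | starting material
2 | 5-bromo-2-(tert-butyldimethylsilyloxy)-3-methoxybenzaldehyde | COc1cc(Br)cc(C=O)c1O[Si](C)(C)C(C)(C)C | intermediate
3 | 5-bromo-2-(tert-butyldimethylsilyloxy)-3-methoxystyrene | C=Cc1cc(Br)cc(OC)c1O[Si](C)(C)C(C)(C)C | intermediate
4 | 9-{2-[5-bromo-2-(tert-butyldimethylsilyloxy)-3-methoxyphenyl]ethyl}-9-borabicyclo[3.3.1]nonane (not isolated) | COc1cc(Br)cc(CCB2C3CCCC2CCC3)c1O[Si](C)(C)C(C)(C)C | intermediate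
5 | 2-[5-bromo-2-(tert-butyldimethylsilyloxy)-3-methoxyphenyl]ethanol | COc1cc(Br)cc(CCO)c1O[Si](C)(C)C(C)(C)C | intermediate
6 | 2-[5-bromo-2-(tert-butyldimethylsilyloxy)-3-methoxyphenyl]acetaldehyde (not isolated) | COc1cc(Br)cc(CC=O)c1O[Si](C)(C)C(C)(C)C | intermediate
7 | 2-[5-bromo-2-(tert-butyldimethylsilyloxy)-3-methoxyphenyl]acetic acid | COc1cc(Br)cc(CC(=O)O)c1O[Si](C)(C)C(C)(C)C | intermediate
8 | 2-[5-bromo-2-(tert-butyldimethylsilyloxy)-3-methoxyphenyl]acetyl chloride | COc1cc(Br)cc(CC(Cl)=O)c1O[Si](C)(C)C(C)(C)C | intermediate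
9 | syringaldehyde | COc1cc(C=O)cc(OC)c1O | starting material
10 | 4-formyl-2,6-dimethoxyphenyl pivalate | COc1cc(C=O)cc(OC)c1OC(=O)C(C)(C)C | intermediate
11 | [5-bromo-2-(tert-butyldimethylsilyloxy)-3-methoxyphenyl]ketene (not isolated) | COc1cc(Br)cc(C=C=O)c1O[Si](C)(C)C(C)(C)C | intermediate
12 | (3S,4S)-cis-3-[5-bromo-2-(tert-butyldimethylsilyloxy)-3-methoxyphenyl]-4-[3,5-dimethoxy-4-(pivaloyloxy)phenyl]oxetan-2-one | COc1cc([C@H]2OC(=O)[C@H]2c3cc(Br)cc(OC)c3O[Si](C)(C)C(C)(C)C)cc(OC)c1OC(=O)C(C)(C)C | intermediate
13 | tetrabutylammonium 4-bromo-2-{(3S,4S)-4-[3,5-dimethoxy-4-(pivaloyloxy)phenyl]-2-oxooxetan-3-yl}-6-methoxyphenoxide (not isolated) | COc1cc([C@H]2OC(=O)[C@H]2c3cc(Br)cc(OC)c3[O-])cc(OC)c1OC(=O)C(C)(C)C.CCCC[N+](CCCC)(CCCC)CCCC | intermediate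
14 | (2R,3S)-cis-5-bromo-2-[3,5-dimethoxy-4-(pivaloyloxy)phenyl]-7-methoxy-2,3-dihydrobenzofuran-3-carboxylic acid | COc1cc([C@@H]2Oc3c(OC)cc(Br)cc3[C@@H]2C(=O)O)cc(OC)c1OC(=O)C(C)(C)C | intermediate
15 | methyl (2R,3S)-cis-5-bromo-2-[3,5-dimethoxy-4-(pivaloyloxy)phenyl]-7-methoxy-2,3-dihydrobenzofuran-3-carboxylate | COc1cc([C@@H]2Oc3c(OC)cc(Br)cc3[C@@H]2C(=O)OC)cc(OC)c1OC(=O)C(C)(C)C | intermediate
16 | methyl (2R,3R)-trans-5-bromo-2-[3,5-dimethoxy-4-(pivaloyloxy)phenyl]-7-methoxy-2,3-dihydrobenzofuran-3-carboxylate | COc1cc([C@@H]2Oc3c(OC)cc(Br)cc3[C@H]2C(=O)OC)cc(OC)c1OC(=O)C(C)(C)C | intermediate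
17 | methyl acrylate | C=CC(=O)OC | starting material
18 | methyl (2R,3R)-trans-2-[3,5-dimethoxy-4-(pivaloyloxy)phenyl]-7-methoxy-5-[(E)-3-methoxy-3-oxoprop-1-enyl]-2,3-dihydrobenzofuran-3-carboxylate | COc1cc([C@@H]2Oc3c(OC)cc(/C=C/C(=O)OC)cc3[C@H]2C(=O)OC)cc(OC)c1OC(=O)C(C)(C)C | intermediate
19 | (2R,3S)-2-(4-hydroxy-3,5-dimethoxyphenyl)-3-(hydroxymethyl)-5-[(E)-3-hydroxyprop-1-enyl]-7-methoxy-2,3-dihydrobenzofuran | COc1cc([C@@H]2Oc3c(OC)cc(/C=C/CO)cc3[C@H]2CO)cc(OC)c1O | target

**Step count**
Total: 12 steps. Longest linear sequence: 11 steps (1 to 19 through steps 1–5 and 7–12).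

**Steps most likely to fail**

Step 7.
- The alkaloid also catalyses dimerisation of the arylketene, which may outrun addition to the aromatic aldehyde.
- The aldol event may pass through an open rather than the closed transition state, with weak control of the aldehyde face. A trans isomer formed this way carries the wrong C4 and would erode the enantiomeric purity of everything downstream unless it is removed.
- Fallback (auxiliary-controlled aldol plus lactonisation, known chemistry), from 8 and 10 back to 12. Acid chloride 8 acylates (S)-4-benzyloxazolidin-2-one that has been deprotonated with n-BuLi (THF, −78 °C), giving the imide (S)-4-benzyl-3-(arylacetyl)oxazolidin-2-one F1. Enolisation with Bu2BOTf/i-Pr2NEt and addition of 10 (Evans syn-aldol) should give the (2S,3S)-syn-aldol imide F2. A short treatment with LiOH/H2O2 at 0 °C, which the hindered pivalate and the ortho-flanked silyl ether should outlast, frees the (2S,3S)-β-hydroxy acid F3. PhSO2Cl in pyridine at 0 °C closes F3 by carboxyl activation, with retention at both centres, to 12.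

Step 8.
- The phenoxide may add to the acyl carbon, and the resulting benzofuranone aldolate may be drained by retro-aldol cleavage or dehydration before it returns to the lactone.
- Deprotonation at C3 may be followed by β-elimination of the carboxylate.
- Partial ionisation at C4 would give loss of stereochemical fidelity or loss of CO2.
- Fallback (acyl opening, then Mitsunobu closure, known chemistry), from 12 back to 15. DMAP-catalysed methanolysis (MeOH, i-Pr2NEt, DMAP, 0 °C) cleaves the acyl–oxygen bond and gives the methyl (2S,3S)-β-hydroxy ester F4 with both centres intact. Bu4NF buffered with AcOH (THF, 0 °C) gives the free phenol F5. Mitsunobu cyclodehydration (PPh3, DIAD, THF, 0 °C) activates the benzylic hydroxyl group, and the phenol displaces it with inversion (5-exo-tet) to give 15.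

Step 10.
- Proton exchange at C3 may be too slow with the amidine.
- The ester enolate may expel the ring A phenoxide, which would open the ring and erase C2.
- Fallback (the stereochemical correction is moved to the aldehyde level, which lies on the way to the CH2OH group), from 15 back to 19. i-Bu2AlH (1.1 equiv, toluene, −78 °C) stops at the (2R,3S)-cis-3-carbaldehyde F6. Its much more acidic C3–H equilibrates with Et3N in CH2Cl2 at rt to the (2R,3R)-trans-3-carbaldehyde F7. NaBH4 (THF/MeOH, 0 °C) gives the (2R,3S)-trans-3-hydroxymethyl bromide F8. Heck coupling with 17 under the conditions of step 11 gives the E-cinnamate F9, and i-Bu2AlH as in step 12 gives 19.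

**Further compounds**
F1 | step 7 | (S)-4-benzyl-3-{2-[5-bromo-2-(tert-butyldimethylsilyloxy)-3-methoxyphenyl]acetyl}oxazolidin-2-one | COc1cc(Br)cc(CC(=O)N2[C@@H](Cc3ccccc3)COC2=O)c1O[Si](C)(C)C(C)(C)C
F2 | step 7 | (S)-4-benzyl-3-{(2S,3S)-2-[5-bromo-2-(tert-butyldimethylsilyloxy)-3-methoxyphenyl]-3-[3,5-dimethoxy-4-(pivaloyloxy)phenyl]-3-hydroxypropanoyl}oxazolidin-2-one | COc1cc([C@@H](O)[C@@H](C(=O)N2[C@@H](Cc3ccccc3)COC2=O)c4cc(Br)cc(OC)c4O[Si](C)(C)C(C)(C)C)cc(OC)c1OC(=O)C(C)(C)C
F3 | step 7 | (2S,3S)-2-[5-bromo-2-(tert-butyldimethylsilyloxy)-3-methoxyphenyl]-3-[3,5-dimethoxy-4-(pivaloyloxy)phenyl]-3-hydroxypropanoic acid | COc1cc([C@@H](O)[C@@H](C(=O)O)c2cc(Br)cc(OC)c2O[Si](C)(C)C(C)(C)C)cc(OC)c1OC(=O)C(C)(C)C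
F4 | step 8 | methyl (2S,3S)-2-[5-bromo-2-(tert-butyldimethylsilyloxy)-3-methoxyphenyl]-3-[3,5-dimethoxy-4-(pivaloyloxy)phenyl]-3-hydroxypropanoate | COc1cc([C@@H](O)[C@@H](C(=O)OC)c2cc(Br)cc(OC)c2O[Si](C)(C)C(C)(C)C)cc(OC)c1OC(=O)C(C)(C)C
F5 | step 8 | methyl (2S,3S)-2-(5-bromo-2-hydroxy-3-methoxyphenyl)-3-[3,5-dimethoxy-4-(pivaloyloxy)phenyl]-3-hydroxypropanoate | COc1cc([C@@H](O)[C@@H](C(=O)OC)c2cc(Br)cc(OC)c2O)cc(OC)c1OC(=O)C(C)(C)C
F6 | step 10 | 4-[(2R,3S)-cis-5-bromo-3-formyl-7-methoxy-2,3-dihydrobenzofuran-2-yl]-2,6-dimethoxyphenyl pivalate | COc1cc([C@@H]2Oc3c(OC)cc(Br)cc3[C@@H]2C=O)cc(OC)c1OC(=O)C(C)(C)C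
F7 | step 10 | 4-[(2R,3R)-trans-5-bromo-3-formyl-7-methoxy-2,3-dihydrobenzofuran-2-yl]-2,6-dimethoxyphenyl pivalate | COc1cc([C@@H]2Oc3c(OC)cc(Br)cc3[C@H]2C=O)cc(OC)c1OC(=O)C(C)(C)C
F8 | step 10 | 4-[(2R,3S)-trans-5-bromo-3-(hydroxymethyl)-7-methoxy-2,3-dihydrobenzofuran-2-yl]-2,6-dimethoxyphenyl pivalate | COc1cc([C@@H]2Oc3c(OC)cc(Br)cc3[C@H]2CO)cc(OC)c1OC(=O)C(C)(C)C
F9 | step 10 | methyl (E)-3-{(2R,3S)-trans-2-[3,5-dimethoxy-4-(pivaloyloxy)phenyl]-3-(hydroxymethyl)-7-methoxy-2,3-dihydrobenzofuran-5-yl}acrylate | COc1cc([C@@H]2Oc3c(OC)cc(/C=C/C(=O)OC)cc3[C@H]2CO)cc(OC)c1OC(=O)C(C)(C)C
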